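The benzyl ester between rings A and B is never made from a hindered benzoic acid: ring A is grown on it. The acetoacetate of the protected ring B alcohol (two MOM ethers, dioxolane, tert-butyl ester) and methyl crotonate are joined by a Michael–Claisen annulation. This forms C1–C6 and C3–C4 and closes the ring A carbocycle as a 2,4-dione in one operation. The feature exploited is the 1,3-relation of the C2 and C4 oxygens of ring A. In the dione, C3 is the only methylene flanked by two carbonyls (C1 is flanked too but is a methine), so the formyl carbon enters at C3 alone, before dehydrogenation.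

Key step: step 9

Remarks on the design
- The target is achiral. All ring A intermediates with sp3 centres are racemic, and these centres vanish on aromatization.
- The ring B aldehyde travels as a 1,3-dioxolane and not as an open-chain acetal. The key-step dione is itself an acid and must be freed from its potassium salt in water. An acyclic acetal between two alkoxy groups would not outlast that, and a free aldehyde would condense with C3 of the dione.
- The acetal is installed before the bromine–lithium exchange, and the benzylic hydroxyl is silylated through all organolithium steps.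
- The dioxolane is removed together with the enaminone hydrolysis, hence before DDQ. The acetal C–H of an electron-rich aryl dioxolane is a hydride donor, whereas a formyl-substituted ring B is inert.
- Assumption: the exocyclic C=C of the enaminone is drawn without geometry because rotation in push–pull alkenes is fast. The formyl dione is drawn as one of its rapidly interconverting enol tautomers.

Step 1
Reactants: 1 3,5-dihydroxybenzyl alcohol
Product: 2 [3,5-bis(methoxymethoxy)phenyl]methanol
Conditions: MOMCl (2.1 equiv), K2CO3, acetone, 0 °C → rt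
Reagents that add atoms: chloromethyl methyl ether (MOMCl), COCCl
Why: Williamson-type O-alkylation in which K2CO3 ionizes only the two phenols, so the phenoxides should consume the limited MOMCl much faster than the neutral primary alcohol.

Step 2
Reactants: 2 [3,5-bis(methoxymethoxy)phenyl]methanol
Product: 3 tert-butyl{[3,5-bis(methoxymethoxy)phenyl]methoxy}dimethylsilane
Conditions: TBSCl, imidazole, CH2Cl2, rt
Reagents that add atoms: tert-butyldimethylsilyl chloride (TBSCl), CC(C)(C)[Si](C)(C)Cl
Why: Imidazole-promoted silylation of a primary alcohol removes the acidic proton before the organolithium steps and gives a group orthogonal to all acid-labile groups used later.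

Step 3
Reactants: 3 tert-butyl{[3,5-bis(methoxymethoxy)phenyl]methoxy}dimethylsilane
Product: 6 4-{[(tert-butyldimethylsilyl)oxy]methyl}-2,6-bis(methoxymethoxy)benzaldehyde, via aryllithium 4 (not isolated), via lithium hemiaminal alkoxide 5 (not isolated)
Conditions: n-BuLi (1.2 equiv), THF, 0 °C; DMF, −78 °C → rt; H2O
Reagents that add atoms: N,N-dimethylformamide (DMF), CN(C)C=O
Why: Directed ortho-metalation, in which the two MOM ethers cooperate to make the C–H between them the most acidic and best coordinated site, and DMF holds the carbanion as a hemiaminal alkoxide that releases the aldehyde only on quenching.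

Step 4
Reactants: 6 4-{[(tert-butyldimethylsilyl)oxy]methyl}-2,6-bis(methoxymethoxy)benzaldehyde
Product: 7 3-bromo-4-{[(tert-butyldimethylsilyl)oxy]methyl}-2,6-bis(methoxymethoxy)benzaldehyde
Conditions: NBS (1.0 equiv), MeCN, 0 °C → rt, dark
Reagents that add atoms: N-bromosuccinimide (NBS), O=C1CCC(=O)N1Br
Why: Electrophilic aromatic bromination at one of two symmetry-equivalent positions, each ortho to one MOM ether, para to the other and meta to the formyl group, so one equivalent of NBS in a polar solvent can give only this monobromide and liberates no acid.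

Step 5
Reactants: 7 3-bromo-4-{[(tert-butyldimethylsilyl)oxy]methyl}-2,6-bis(methoxymethoxy)benzaldehyde
Product: 8 2-[3-bromo-4-{[(tert-butyldimethylsilyl)oxy]methyl}-2,6-bis(methoxymethoxy)phenyl]-1,3-dioxolane
Conditions: (TMSOCH2)2, TMSOTf (5 mol %), CH2Cl2, −78 → −30 °C; Et3N quench
Reagents that add atoms: 1,2-bis(trimethylsilyloxy)ethane, C[Si](C)(C)OCCO[Si](C)(C)C
Why: Noyori acetalization runs aprotically at low temperature and is driven by formation of hexamethyldisiloxane, so the MOM and TBS ethers, which protic acid plus a diol would endanger, should stay intact.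

Step 6
Reactants: 8 2-[3-bromo-4-{[(tert-butyldimethylsilyl)oxy]methyl}-2,6-bis(methoxymethoxy)phenyl]-1,3-dioxolane
Product: 10 tert-butyl 6-{[(tert-butyldimethylsilyl)oxy]methyl}-3-(1,3-dioxolan-2-yl)-2,4-bis(methoxymethoxy)benzoate, via aryllithium 9 (not isolated)
Conditions: n-BuLi (1.05 equiv), THF, −78 °C, 10 min; Boc2O, −78 → 0 °C; H2O
Reagents that add atoms: di-tert-butyl dicarbonate (Boc2O), CC(C)(C)OC(=O)OC(=O)OC(C)(C)C
Why: Bromine–lithium exchange at −78 °C outruns attack on acetal or ethers and O-to-C silyl migration from the neighbouring CH2OTBS group, and acylation of aryllithiums by Boc2O is a known direct entry to tert-butyl benzoates whose crowded product resists a second addition.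

Step 7
Reactants: 10 tert-butyl 6-{[(tert-butyldimethylsilyl)oxy]methyl}-3-(1,3-dioxolan-2-yl)-2,4-bis(methoxymethoxy)benzoate
Product: 11 tert-butyl 3-(1,3-dioxolan-2-yl)-6-(hydroxymethyl)-2,4-bis(methoxymethoxy)benzoate
Conditions: TBAF (1.2 equiv), AcOH (1.2 equiv), THF, 0 °C → rt; used at once
Reagents that add atoms: none
Why: Fluoride-induced desilylation buffered with AcOH releases the alcohol rather than the alkoxide, which together with the bulk of the di-ortho-substituted tert-butyl ester should hold back closure to the phthalide.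

Step 8
Reactants: 11 tert-butyl 3-(1,3-dioxolan-2-yl)-6-(hydroxymethyl)-2,4-bis(methoxymethoxy)benzoate; 12 diketene (4-methylideneoxetan-2-one)
Product: 13 [2-(tert-butoxycarbonyl)-4-(1,3-dioxolan-2-yl)-3,5-bis(methoxymethoxy)phenyl]methyl 3-oxobutanoate
Conditions: DMAP (5 mol %), CH2Cl2, −10 °C → rt
Reagents that add atoms: none
Why: Nucleophile-catalysed ring opening of diketene by a primary alcohol (acetoacetylation) proceeds near 0 °C under nearly neutral conditions and without by-product, so neither the acetal nor the hydroxy ester is stressed.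

Step 9
Reactants: 13 [2-(tert-butoxycarbonyl)-4-(1,3-dioxolan-2-yl)-3,5-bis(methoxymethoxy)phenyl]methyl 3-oxobutanoate; 14 methyl (E)-but-2-enoate (methyl crotonate)
Product: 17 [2-(tert-butoxycarbonyl)-4-(1,3-dioxolan-2-yl)-3,5-bis(methoxymethoxy)phenyl]methyl 6-methyl-2,4-dioxocyclohexane-1-carboxylate (racemic trans), via Michael adduct 15 (not isolated), via potassium dione enolate 16 (not isolated)
Conditions: KOt-Bu (1.05 equiv), t-BuOH–THF, 0 °C; 14 (1.5 equiv), rt → 60 °C; cold aq KHSO4 to pH 4
Reagents that add atoms: none
Why: KOt-Bu converts 13 into its stabilized enolate, which adds through C1 to the β-carbon of 14 (bond C1–C6, adduct 15); proton exchange via t-BuOH then populates the enolate of the methyl ketone, whose carbon C3 attacks the methyl ester carbonyl C4 and expels methoxide (bond C3–C4). This is the classical Michael–Claisen (Michael–Dieckmann) annulation of acetoacetates with crotonates to dihydroorsellinates, and the single ring formed, the six-membered carbocycle of ring A, closes in the 6-exo-trig mode. Every stage up to the ring closure is reversible, and the sequence is pulled forward because the dione, a vinylogous acid far more acidic than the alcohols present, is trapped at once as enolate 16. C6 arises without facial bias (racemate) and C1 stays epimerizable between ketone and ester, so equilibration should place ester and methyl trans-diequatorial; both centres are erased in step 11. The selectivity needed is attack on the crotonate rather than on the other acyl or masked acyl groups: the linking ester is deactivated as part of the enolate, the tert-butyl ester is shielded by two ortho substituents and could be reached only through a seven-membered transition state, and the aldehyde is an acetal. One equivalent of a bulky base keeps free alkoxide scarce, which protects the linking ester from exchange, since a released ring B alkoxide would be lost to phthalide formation.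

Step 10
Reactants: 17 [2-(tert-butoxycarbonyl)-4-(1,3-dioxolan-2-yl)-3,5-bis(methoxymethoxy)phenyl]methyl 6-methyl-2,4-dioxocyclohexane-1-carboxylate
Product: 19 [2-(tert-butoxycarbonyl)-4-formyl-3,5-bis(methoxymethoxy)phenyl]methyl 3-formyl-4-hydroxy-6-methyl-2-oxocyclohex-3-ene-1-carboxylate (racemic trans; enol form of the 3-formyl-2,4-dione), via enaminone 18 (not isolated)
Conditions: Me2NCH(OMe)2 (1.3 equiv), toluene, rt; concentrate; 0.5 M HCl, THF, 0 °C → rt
Reagents that add atoms: N,N-dimethylformamide dimethyl acetal, COC(OC)N(C)C; water, O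
Why: Condensation of a cyclic 1,3-dione with an amide acetal needs a carbon that can lose two hydrogens, which between two carbonyls only C3 offers (C1 is a methine, C5 is singly activated), and brief dilute acid then hydrolyses the vinylogous amide and the electron-rich aryl dioxolane, both far more labile than aryl MOM ethers or the tert-butyl ester, while C1 and C6 are not touched.

Step 11
Reactants: 19 [2-(tert-butoxycarbonyl)-4-formyl-3,5-bis(methoxymethoxy)phenyl]methyl 3-formyl-4-hydroxy-6-methyl-2-oxocyclohex-3-ene-1-carboxylate
Product: 20 [2-(tert-butoxycarbonyl)-4-formyl-3,5-bis(methoxymethoxy)phenyl]methyl 3-formyl-2,4-dihydroxy-6-methylbenzoate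
Conditions: DDQ (1.2 equiv), 1,4-dioxane, 80 °C
Reagents that add atoms: none
Why: DDQ dehydrogenation of an enolizable 2-acylcyclohexane-1,3-dione to the resorcinol, in which hydride leaves the tertiary C6–H allylic to the C1=C2 enol of the β-keto ester and proton loss with tautomerization gives the chelated arene, while ring B with its formyl and ester groups is too electron-poor to react.

Step 12
Reactants: 20 [2-(tert-butoxycarbonyl)-4-formyl-3,5-bis(methoxymethoxy)phenyl]methyl 3-formyl-2,4-dihydroxy-6-methylbenzoate
Product: 21 barbatolic acid (3-formyl-6-{[(3-formyl-2,4-dihydroxy-6-methylbenzoyl)oxy]methyl}-2,4-dihydroxybenzoic acid)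
Conditions: TFA–CH2Cl2 (1:1), H2O (5 vol %), 0 °C → rt
Reagents that add atoms: none
Why: Acidolysis cleaves the tert-butyl ester through the tert-butyl cation and hydrolyses both MOM acetals, whereas the linking ester should survive because its benzylic carbon is meta to both ring B oxygens and cannot ionize and its carbonyl is di-ortho-substituted and chelated.

Compound list
1 | 3,5-dihydroxybenzyl alcohol | OCc1cc(O)cc(O)c1 | starting material
2 | [3,5-bis(methoxymethoxy)phenyl]methanol | OCc1cc(OCOC)cc(OCOC)c1 | intermediate
3 | tert-butyl{[3,5-bis(methoxymethoxy)phenyl]methoxy}dimethylsilane | CC(C)(C)[Si](C)(C)OCc1cc(OCOC)cc(OCOC)c1 | intermediate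
4 | [4-{[(tert-butyldimethylsilyl)oxy]methyl}-2,6-bis(methoxymethoxy)phenyl]lithium | [Li]c1c(OCOC)cc(CO[Si](C)(C)C(C)(C)C)cc1OCOC | intermediate (not isolated)
5 | lithium [4-{[(tert-butyldimethylsilyl)oxy]methyl}-2,6-bis(methoxymethoxy)phenyl](dimethylamino)methanolate (racemic) | [Li+].[O-]C(N(C)C)c1c(OCOC)cc(CO[Si](C)(C)C(C)(C)C)cc1OCOC | intermediate (not isolated)
6 | 4-{[(tert-butyldimethylsilyl)oxy]methyl}-2,6-bis(methoxymethoxy)benzaldehyde | O=Cc1c(OCOC)cc(CO[Si](C)(C)C(C)(C)C)cc1OCOC | intermediate
7 | 3-bromo-4-{[(tert-butyldimethylsilyl)oxy]methyl}-2,6-bis(methoxymethoxy)benzaldehyde | O=Cc1c(OCOC)cc(CO[Si](C)(C)C(C)(C)C)c(Br)c1OCOC | intermediate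
8 | 2-[3-bromo-4-{[(tert-butyldimethylsilyl)oxy]methyl}-2,6-bis(methoxymethoxy)phenyl]-1,3-dioxolane | Brc1c(CO[Si](C)(C)C(C)(C)C)cc(OCOC)c(C2OCCO2)c1OCOC | intermediate
9 | [6-{[(tert-butyldimethylsilyl)oxy]methyl}-3-(1,3-dioxolan-2-yl)-2,4-bis(methoxymethoxy)phenyl]lithium | [Li]c1c(CO[Si](C)(C)C(C)(C)C)cc(OCOC)c(C2OCCO2)c1OCOC | intermediate (not isolated)
10 | tert-butyl 6-{[(tert-butyldimethylsilyl)oxy]methyl}-3-(1,3-dioxolan-2-yl)-2,4-bis(methoxymethoxy)benzoate | CC(C)(C)OC(=O)c1c(CO[Si](C)(C)C(C)(C)C)cc(OCOC)c(C2OCCO2)c1OCOC | intermediate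
11 | tert-butyl 3-(1,3-dioxolan-2-yl)-6-(hydroxymethyl)-2,4-bis(methoxymethoxy)benzoate | CC(C)(C)OC(=O)c1c(CO)cc(OCOC)c(C2OCCO2)c1OCOC | intermediate
12 | diketene (4-methylideneoxetan-2-one) | C=C1CC(=O)O1 | starting material
13 | [2-(tert-butoxycarbonyl)-4-(1,3-dioxolan-2-yl)-3,5-bis(methoxymethoxy)phenyl]methyl 3-oxobutanoate | CC(=O)CC(=O)OCc1cc(OCOC)c(C2OCCO2)c(OCOC)c1C(=O)OC(C)(C)C | intermediate
14 | methyl (E)-but-2-enoate | C/C=C/C(=O)OC | starting material
15 | 1-{[2-(tert-butoxycarbonyl)-4-(1,3-dioxolan-2-yl)-3,5-bis(methoxymethoxy)phenyl]methyl} 5-methyl 2-acetyl-3-methylpentanedioate (racemic, epimerizable diastereomer mixture) | CC(=O)C(C(C)CC(=O)OC)C(=O)OCc1cc(OCOC)c(C2OCCO2)c(OCOC)c1C(=O)OC(C)(C)C | intermediate (not isolated)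
16 | potassium enolate of 17, charge spread over O2–C2–C3–C4–O4 (racemic trans) | [K+].C[C@@H]1CC(=O)C=C([O-])[C@H]1C(=O)OCc1cc(OCOC)c(C2OCCO2)c(OCOC)c1C(=O)OC(C)(C)C | intermediate (not isolated)
17 | [2-(tert-butoxycarbonyl)-4-(1,3-dioxolan-2-yl)-3,5-bis(methoxymethoxy)phenyl]methyl 6-methyl-2,4-dioxocyclohexane-1-carboxylate (racemic trans, one enantiomer drawn, largely enolized) | C[C@@H]1CC(=O)CC(=O)[C@H]1C(=O)OCc1cc(OCOC)c(C2OCCO2)c(OCOC)c1C(=O)OC(C)(C)C | intermediate
18 | [2-(tert-butoxycarbonyl)-4-(1,3-dioxolan-2-yl)-3,5-bis(methoxymethoxy)phenyl]methyl 3-[(dimethylamino)methylidene]-6-methyl-2,4-dioxocyclohexane-1-carboxylate (racemic trans) | C[C@@H]1CC(=O)C(=CN(C)C)C(=O)[C@H]1C(=O)OCc1cc(OCOC)c(C2OCCO2)c(OCOC)c1C(=O)OC(C)(C)C | intermediate (not isolated)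
19 | [2-(tert-butoxycarbonyl)-4-formyl-3,5-bis(methoxymethoxy)phenyl]methyl 3-formyl-4-hydroxy-6-methyl-2-oxocyclohex-3-ene-1-carboxylate (racemic trans) | C[C@@H]1CC(O)=C(C=O)C(=O)[C@H]1C(=O)OCc1cc(OCOC)c(C=O)c(OCOC)c1C(=O)OC(C)(C)C | intermediate
20 | [2-(tert-butoxycarbonyl)-4-formyl-3,5-bis(methoxymethoxy)phenyl]methyl 3-formyl-2,4-dihydroxy-6-methylbenzoate | Cc1cc(O)c(C=O)c(O)c1C(=O)OCc1cc(OCOC)c(C=O)c(OCOC)c1C(=O)OC(C)(C)C | intermediate
21 | barbatolic acid | Cc1cc(O)c(C=O)c(O)c1C(=O)OCc1cc(O)c(C=O)c(O)c1C(=O)O | target

Total step count: 12. Longest linear sequence: 12 steps (1 to 21); 12 and 14 are bought and enter directly.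

Steps most likely to fail

Step 9. The linking β-keto ester may be cleaved by alkoxide exchange, after which the released ring B alkoxide lactonizes irreversibly onto the tert-butyl ester. The sequence may also stall after the conjugate addition.

The fallback builds the dione away from ring B and transfers it afterwards. Commercial tert-butyl acetoacetate and 14 are annulated under the same Michael–Claisen conditions (KOt-Bu, t-BuOH) to tert-butyl 6-methyl-2,4-dioxocyclohexane-1-carboxylate F1. Heating F1 with alcohol 11 in toluene, with removal of t-BuOH, exchanges the ester by the known thermal pathway of tert-butyl β-keto esters. That pathway runs through the acylketene 5-methyl-4-(oxomethylidene)cyclohexane-1,3-dione F2, which the primary alcohol captures. Ring B then never meets a strong base. The fallback sets out from 11 and 14 and comes back at 17.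

Step 11. Hydride abstraction from the strongly chelated, electron-poor tricarbonyl system may be sluggish. Loss of the formyl group or further oxidation at the C6 methyl group may compete on prolonged heating.

The fallback replaces dehydrogenation by selenoxide elimination on the enaminone, in which C3 carries no hydrogen.
- Compound 18 is isolated instead of being hydrolysed and is treated with PhSeCl–pyridine in CH2Cl2, the known selenenylation of cyclic β-keto esters at the methine. Attack anti to the C6 methyl should give the C1 phenylselanyl enaminone F3, with selenium cis to C6–H.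
- H2O2 at 0 °C gives the selenoxide F4. Its only β-hydrogen is C6–H, so syn elimination installs C1=C6, and tautomerization leads to the aromatic dimethyliminium phenolate F5.
- 0.5 M HCl in THF hydrolyses the iminium group and the dioxolane together.

The fallback sets out from 18 and comes back at 20.

Step 6. Silyl migration from oxygen to the carbanion, or slow acyl transfer to a carbanion flanked by two ortho groups, may end in simple protonation of the aryllithium.

The fallback forms the C–C bond with the smallest electrophile and makes the ester at the alkyl side. Aryllithium 9 is quenched at −78 °C with CO2 to the lithium benzoate F6. Titration with cold dilute HCl to pH 4 gives 6-{[(tert-butyldimethylsilyl)oxy]methyl}-3-(1,3-dioxolan-2-yl)-2,4-bis(methoxymethoxy)benzoic acid F7. F7 is then esterified under neutral conditions with N,N-dimethylformamide di-tert-butyl acetal in toluene at 80 °C, a method that does not depend on access to the hindered carbonyl. The fallback sets out from 9 and comes back at 10.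

Further compounds
F1 | step 9 | tert-butyl 6-methyl-2,4-dioxocyclohexane-1-carboxylate (racemic trans) | C[C@@H]1CC(=O)CC(=O)[C@H]1C(=O)OC(C)(C)C
F2 | step 9 | 5-methyl-4-(oxomethylidene)cyclohexane-1,3-dione (racemic acylketene) | C[C@@H]1CC(=O)CC(=O)C1=C=O
F3 | step 11 | [2-(tert-butoxycarbonyl)-4-(1,3-dioxolan-2-yl)-3,5-bis(methoxymethoxy)phenyl]methyl 3-[(dimethylamino)methylidene]-6-methyl-2,4-dioxo-1-(phenylselanyl)cyclohexane-1-carboxylate (racemic, Se trans to methyl) | C[C@@H]1CC(=O)C(=CN(C)C)C(=O)[C@]1([Se]c1ccccc1)C(=O)OCc1cc(OCOC)c(C2OCCO2)c(OCOC)c1C(=O)OC(C)(C)C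
F4 | step 11 | selenoxide of F3 (racemic, mixture at selenium) | C[C@@H]1CC(=O)C(=CN(C)C)C(=O)[C@]1([Se](=O)c1ccccc1)C(=O)OCc1cc(OCOC)c(C2OCCO2)c(OCOC)c1C(=O)OC(C)(C)C
F5 | step 11 | [2-(tert-butoxycarbonyl)-4-(1,3-dioxolan-2-yl)-3,5-bis(methoxymethoxy)phenyl]methyl 3-[(dimethyliminio)methyl]-4-hydroxy-6-methyl-2-oxidobenzoate | C[N+](C)=Cc1c(O)cc(C)c(C(=O)OCc2cc(OCOC)c(C3OCCO3)c(OCOC)c2C(=O)OC(C)(C)C)c1[O-]
F6 | step 6 | lithium 6-{[(tert-butyldimethylsilyl)oxy]methyl}-3-(1,3-dioxolan-2-yl)-2,4-bis(methoxymethoxy)benzoate | [Li+].[O-]C(=O)c1c(CO[Si](C)(C)C(C)(C)C)cc(OCOC)c(C2OCCO2)c1OCOC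
F7 | step 6 | 6-{[(tert-butyldimethylsilyl)oxy]methyl}-3-(1,3-dioxolan-2-yl)-2,4-bis(methoxymethoxy)benzoic acid | OC(=O)c1c(CO[Si](C)(C)C(C)(C)C)cc(OCOC)c(C2OCCO2)c1OCOC
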